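The numbers in the tables stem from a simulated flask with made-up constants; noise was put on by code.

1. Start with an easy count: what one reacted electrophile costs you in nucleophile. In the delta run the target reads 3.7% early and 2.9% late while the solid falls to 18.3%, so what forms goes on to over-reaction product, and each electrophile takes two nucleophiles.

all flasks: solid electrophile 0.10 M; gas 6.5 mM (held)
- eta: nucleophile 0.073 M; run made earlier
- delta: nucleophile 0.14 M; run made earlier
- gamma: nucleophile 0.18 M; run made earlier
- ash: nucleophile 0.210 M; time 4.0 d
- elm: nucleophile 0.100 M; time 4.0 d

| run | time / d | solid electrophile / % | target / % |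
|---|---|---|---|
| eta | 0.250 | 72.4 | 2.9 |
| eta | 0.625 | 64.5 | 3.7 |
| eta | 1.25 | 56.2 | 3.2 |
| eta | 2.08 | 49.7 | 3.0 |
| eta | 3.00 | 43.7 | 3.0 |
| delta | 0.208 | 71.7 | 2.3 |
| delta | 0.417 | 65.3 | 3.7 |
| delta | 0.833 | 51.9 | 2.6 |
| delta | 1.67 | 35.7 | 2.4 |
| delta | 3.00 | 18.3 | 2.9 |
| gamma | 0.250 | 68.5 | 2.8 |
| gamma | 0.625 | 54.3 | 2.7 |
| gamma | 1.25 | 34.4 | 2.2 |
| gamma | 2.08 | 16.2 | 3.3 |
| gamma | 3.00 | 3.4 | 4.1 |

(scatter of a reading: 0.5 percentage points)

- solid, in amounts per volume of the solution: solid electrophile
- at the start none of free base is dissolved
- steps under discussion: gas <-> free base; solid electrophile <-> electrophile; nucleophile + acid set free <-> protonated nucleophile; nucleophile + target -> over-reaction product; electrophile + nucleophile -> acid set free + target; acid set free + free base <-> salt of the base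
- at the start none of the solid electrophile is in solution
- what has only dissolved of solid electrophile counts as not reacted

- part of the solid electrophile that has reacted (what has only dissolved counts as not reacted) at the end, ash
- part of the solid electrophile that has reacted (what has only dissolved counts as not reacted) at the end, elm
- what raising the concentration of nucleophile from its lowest to its highest value here does to the part of the solid electrophile that has reacted (what has only dissolved counts as not reacted) (changes below 5 percentage points count as none) (it falls / it rises / no change)

2. Reckon elm at two nucleophiles each: the charge allows 50.0% of the solid. Go round once more: the standing target took one nucleophile, not two. Adding that reading before halving gives 51.4%. This is the nucleophile ceiling: the share of solid electrophile that the charged nucleophile, in elm the limiting reagent, can turn over at this count. For ash the first round gives 105%, so its charge sets no such bound.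

3. Now turn the question round. For no change, ash would have to finish within 5 percentage points of elm. The gamma run speaks against that, with 0.18 M of nucleophile, less than ash. By 3.00 d its solid reads 3.4%. Take the 27.6% that the eta run had lost at its first reading as an upper guess for what merely dissolved, and gamma has reacted about 69.0%, above elm's ceiling. My reckoning: elm at 4.0 d stands under its ceiling, and the part reacted rises.

4. The forecast says 91% for ash, 48% for elm and it rises, on the same count: “each electrophile consumes about two nucleophiles”.

5. The flask gives 88.0% for ash and 45.1% for elm, so it rises, by 43 points.

    gas ⇌ free base, rate k1*(csat - [free base]) (kL = 0.110 /min)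
    solid electrophile ⇌ electrophile, rate k2*(cs2 - [electrophile]) while solid is left; crystals form when [electrophile] > cs2 (solubility = 26.0 mM, k = 0.0120 /min)
    nucleophile + acid set free ⇌ protonated nucleophile, settled at all times (K = 140 /M)
    nucleophile + target → over-reaction product (k = 0.0580 /M/min)
    electrophile + nucleophile → acid set free + target (k = 0.00720 /M/min)
    acid set free + free base ⇌ salt of the base, settled at all times (K = 7.90 × 10⁶ /M)

6. The nucleophile charge is the main reason: ash with elm's charge gives 45.1% instead of 88.0%. Elm at 4.0 d still has 13.1% of its nucleophile free. By 40.0 d its free nucleophile stands at 0% with 22.4% of the solid undissolved, and the reacted part is 51.6%, against the ceiling of 51.4%.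

7. On a neighbour, the same flask as elm but with 0.025 M of nucleophile, the ceiling gives 14.0%. The computed result is 12.3%, with 14% of its nucleophile still free.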